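Ring B is disconnected at C8–C9: the exocyclic methylene C8=C17 next to the C11 methylene branch on C9 is read as a terminal alkyne (C8≡C17) that has added across a vinyl group (C9=C11). One palladium-catalysed borylative enyne cyclisation closes ring B 6-exo, creates the methylene, sets C9 and leaves a C11 boronate, which is then homologated (C12) and joined to the C13–C16 unit by boron-ate chemistry before acylation. The precursor is a ring-A 1,7-enyne (butynyl arm on C5, vinyl and methyl on C10, methyl and ester on C4) whose three stereocentres are excised intact from (+)-podocarpic acid by degrading its aromatic ring.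

Key step: step 8

Remark: labdane numbering is used throughout; (+)-podocarpic acid is taken as the natural (4S,5R,10S) enantiomer, whose C4 (α-CH3, β-carboxyl), C5 (α-H) and C10 (β-CH3) configurations are those of the target.

Step 1
Reactants: 1 (+)-podocarpic acid
Product: 2 methyl 12-methoxypodocarpa-8,11,13-trien-19-oate
Conditions: MeI (excess), K2CO3, DMF, 25 °C
Reagents that add atoms: iodomethane, CI
Why: Carboxylate and phenoxide are both O-methylated by SN2 on MeI (Williamson-type alkylation), the reliable way to esterify the hindered axial C19 acid, and no stereocentre is involved, so C4, C5 and C10 are carried over from 1.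

Step 2
Reactants: 2 methyl 12-methoxypodocarpa-8,11,13-trien-19-oate
Product: 3 (1S,2R,3S)-2-(2-carboxyethyl)-3-(methoxycarbonyl)-1,3-dimethylcyclohexane-1-carboxylic acid
Conditions: RuCl3·xH2O (cat.), NaIO4, CCl4/MeCN/H2O, 25 °C
Reagents that add atoms: sodium periodate, [Na+].[O-]I(=O)(=O)=O; water, O
Why: RuO4 formed in situ degrades the electron-rich anisole ring (ruthenium-catalysed oxidative arene cleavage) so that only its two ring-fusion carbons survive as the C9 and C8 carboxylic acids, while saturated ring A with C4, C5 and C10 is not attacked.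

Step 3
Reactants: 3 (1S,2R,3S)-2-(2-carboxyethyl)-3-(methoxycarbonyl)-1,3-dimethylcyclohexane-1-carboxylic acid
Product: 4 (1S,2R,3S)-3-(methoxycarbonyl)-2-(3-methoxy-3-oxopropyl)-1,3-dimethylcyclohexane-1-carboxylic acid
Conditions: MeOH, H2SO4 (cat.), 25 °C
Reagents that add atoms: methanol, CO
Why: Fischer esterification discriminates the primary C8 acid from the C9 acid, which sits on quaternary C10 next to the substituted C5 and should not esterify under these conditions.

Step 4
Reactants: 4 (1S,2R,3S)-3-(methoxycarbonyl)-2-(3-methoxy-3-oxopropyl)-1,3-dimethylcyclohexane-1-carboxylic acid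
Product: 5 methyl (1S,2R,3S)-3-(hydroxymethyl)-2-(3-methoxy-3-oxopropyl)-1,3-dimethylcyclohexane-1-carboxylate
Conditions: BH3·THF, THF, 0 → 25 °C; then MeOH
Reagents that add atoms: none
Why: Borane reduces a free carboxylic acid through its acyloxyborane much faster than it touches esters, so only the C9 acid should become the neopentyl alcohol (chemoselective borane reduction).

Step 5
Reactants: 5 methyl (1S,2R,3S)-3-(hydroxymethyl)-2-(3-methoxy-3-oxopropyl)-1,3-dimethylcyclohexane-1-carboxylate
Product: 6 methyl (1S,2R,3S)-3-formyl-2-(3-methoxy-3-oxopropyl)-1,3-dimethylcyclohexane-1-carboxylate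
Conditions: Dess–Martin periodinane, CH2Cl2, 25 °C
Reagents that add atoms: none
Why: Dess–Martin oxidation stops at the aldehyde, which has no α-hydrogen (C10 is quaternary) and therefore cannot epimerise or enolise.

Step 6
Reactants: 6 methyl (1S,2R,3S)-3-formyl-2-(3-methoxy-3-oxopropyl)-1,3-dimethylcyclohexane-1-carboxylate
Product: 7 methyl (1S,2R,3R)-3-ethenyl-2-(3-methoxy-3-oxopropyl)-1,3-dimethylcyclohexane-1-carboxylate
Conditions: Ph3PCH3Br, KN(SiMe3)2, THF, 0 → 25 °C
Reagents that add atoms: methyltriphenylphosphonium bromide, C[P+](c1ccccc1)(c1ccccc1)c1ccccc1.[Br-]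
Why: Wittig methylenation turns the C9 aldehyde into the C9=C11 vinyl group, the non-stabilised ylide reacting with the aldehyde much faster than with the two esters.

Step 7
Reactants: 7 methyl (1S,2R,3R)-3-ethenyl-2-(3-methoxy-3-oxopropyl)-1,3-dimethylcyclohexane-1-carboxylate
Product: 9 methyl (1S,2R,3R)-2-(but-3-yn-1-yl)-3-ethenyl-1,3-dimethylcyclohexane-1-carboxylate, via aldehyde 8 (not isolated)
Conditions: i-Bu2AlH (1.1 equiv), CH2Cl2, −78 °C; then MeOH, K2CO3, dimethyl (1-diazo-2-oxopropyl)phosphonate, −78 → 25 °C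
Reagents that add atoms: dimethyl (1-diazo-2-oxopropyl)phosphonate, COP(=O)(OC)C(=[N+]=[N-])C(C)=O
Why: i-Bu2AlH at −78 °C should reduce the unhindered C8 ester to the aldehyde while the axial neopentyl C19 ester is left, and Seyferth–Gilbert homologation with the Ohira–Bestmann reagent in the same flask converts the aldehyde released on methanol quench into the terminal alkyne C8≡C17.

Step 8
Reactants: 9 methyl (1S,2R,3R)-2-(but-3-yn-1-yl)-3-ethenyl-1,3-dimethylcyclohexane-1-carboxylate; 10 bis(pinacolato)diboron
Product: 11 methyl 11-(4,4,5,5-tetramethyl-1,3,2-dioxaborolan-2-yl)-12,13,14,15,16-pentanorlabd-8(17)-en-19-oate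
Conditions: Pd(OAc)2 (5 mol %), B2pin2 (1.3 equiv), MeOH (1 equiv), toluene, 50 °C
Reagents that add atoms: none
Why: Pd(OAc)2, B2pin2 and MeOH generate a palladium hydride that adds syn across the terminal alkyne with H on C17 and Pd on C8 (the regiochemistry that lets the vinyl group chelate), the alkenylpalladium inserts the C9=C11 vinyl group, and the resulting primary C11–Pd bond is transmetallated by B2pin2 and reductively eliminated to the C11–B bond faster than β-hydride loss from C9. The closest known reaction type is the palladium-catalysed borylative cyclisation of 1,6- and 1,7-enynes, which gives exo-alkylidene rings carrying a homoallylic boronate. Ring B closes in the 6-exo-trig mode by formation of the C8–C9 bond. C9 is set by substrate control: in the chair-like transition state on the ring-A template the C5 arm and the C10 vinyl group are trans-diequatorial (the arm is cis to the axial C10 methyl), and the vinyl terminus C11 points equatorially, away from C5 and from the axial H5 and H7, so H9 should end axial and anti to the C10 methyl and the CH2B arm equatorial (β). The step needs Pd on C8 and not on C17, cyclisation before borylation of the alkenylpalladium, and borylation before β-hydride loss; the all-carbon tether with two quaternary carbons accelerates ring closure, the vinyl group on quaternary C10 has no allylic hydrogen for an Alder-ene path, and the excess diboron secures the capture.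

Step 9
Reactants: 11 methyl 11-(4,4,5,5-tetramethyl-1,3,2-dioxaborolan-2-yl)-12,13,14,15,16-pentanorlabd-8(17)-en-19-oate
Product: 13 methyl 12-(4,4,5,5-tetramethyl-1,3,2-dioxaborolan-2-yl)-13,14,15,16-tetranorlabd-8(17)-en-19-oate, via chloromethylboronate complex 12 (not isolated)
Conditions: BrCH2Cl, n-BuLi, THF, −78 → 25 °C
Reagents that add atoms: bromochloromethane, ClCBr
Why: Matteson homologation, in which LiCH2Cl made in situ adds to boron and the C11 alkyl group of the ate complex migrates to carbon with loss of chloride, inserts C12 between C11 and boron and leaves C9 and the hindered ester untouched.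

Step 10
Reactants: 14 but-2-yn-1-ol
Product: 16 (Z)-3-iodobut-2-en-1-ol, via alkenylalanate 15 (not isolated)
Conditions: NaAlH2(OCH2CH2OMe)2, THF, 0 → 25 °C; then I2, −78 °C
Reagents that add atoms: iodine, II
Why: Hydroxyl-directed trans-hydroalumination delivers hydride to C2 and aluminium to C3 within a five-membered alanate, so iodinolysis with retention places iodine cis to the CH2OH group (Z).

Step 11
Reactants: 16 (Z)-3-iodobut-2-en-1-ol
Product: 17 (Z)-tert-butyl[(3-iodobut-2-en-1-yl)oxy]dimethylsilane
Conditions: TBSCl, imidazole, CH2Cl2, 25 °C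
Reagents that add atoms: tert-butyldimethylsilyl chloride, CC(C)(C)[Si](C)(C)Cl
Why: Imidazole-promoted silylation of the primary allylic alcohol gives an ether that survives the later lithiation.

Step 12
Reactants: 13 methyl 12-(4,4,5,5-tetramethyl-1,3,2-dioxaborolan-2-yl)-13,14,15,16-tetranorlabd-8(17)-en-19-oate; 17 (Z)-tert-butyl[(3-iodobut-2-en-1-yl)oxy]dimethylsilane
Product: 21 methyl 15-(tert-butyldimethylsilyloxy)labda-8(17),13E-dien-19-oate, via alkenyllithium 18 (not isolated), via alkenylboronate complex 19 (not isolated), via iodoboronate 20 (not isolated)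
Conditions: 17 (1.3 equiv), t-BuLi (2.6 equiv), Et2O, −78 °C; then 13, THF, −78 °C; then I2, MeOH; then NaOMe, MeOH, −78 → 25 °C
Reagents that add atoms: none
Why: In this Zweifel olefination iodine–lithium exchange with retention gives the alkenyllithium, which adds to the primary boronate, iodine then triggers 1,2-migration of the C12 alkyl group, and methoxide-induced anti-elimination of boron and iodide joins C12 to C13 with inversion of the alkene geometry, so the Z iodide should deliver the 13E alkene stereospecifically.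

Step 13
Reactants: 21 methyl 15-(tert-butyldimethylsilyloxy)labda-8(17),13E-dien-19-oate
Product: 22 methyl 15-hydroxylabda-8(17),13E-dien-19-oate
Conditions: Bu4NF, THF, 0 → 25 °C
Reagents that add atoms: none
Why: Fluoride cleaves the Si–O bond (silyl ether deprotection) without affecting the hindered methyl ester or the two alkenes.

Step 14
Reactants: 22 methyl 15-hydroxylabda-8(17),13E-dien-19-oate; 23 palmitoyl chloride
Product: 24 methyl 15-(hexadecanoyloxy)labda-8(17),13E-dien-19-oate
Conditions: pyridine, DMAP (cat.), CH2Cl2, 0 → 25 °C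
Reagents that add atoms: none
Why: DMAP-catalysed acylation of the primary allylic alcohol with the acid chloride gives the palmitate under conditions that leave the C19 methyl ester and both alkenes unchanged.

Compound list

1 | (+)-podocarpic acid (12-hydroxypodocarpa-8,11,13-trien-19-oic acid, 4S,5R,10S) | OC(=O)[C@@]1(C)CCC[C@](C)(c2cc(O)ccc23)[C@H]1CC3 | starting material
2 | methyl 12-methoxypodocarpa-8,11,13-trien-19-oate | COC(=O)[C@@]1(C)CCC[C@](C)(c2cc(OC)ccc23)[C@H]1CC3 | intermediate
3 | (1S,2R,3S)-2-(2-carboxyethyl)-3-(methoxycarbonyl)-1,3-dimethylcyclohexane-1-carboxylic acid (ring-A diacid: C9 acid on C10, C6–C8 acid arm on C5) | COC(=O)[C@@]1(C)CCC[C@](C)(C(=O)O)[C@H]1CCC(=O)O | intermediate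
4 | (1S,2R,3S)-3-(methoxycarbonyl)-2-(3-methoxy-3-oxopropyl)-1,3-dimethylcyclohexane-1-carboxylic acid | COC(=O)[C@@]1(C)CCC[C@](C)(C(=O)O)[C@H]1CCC(=O)OC | intermediate
5 | methyl (1S,2R,3S)-3-(hydroxymethyl)-2-(3-methoxy-3-oxopropyl)-1,3-dimethylcyclohexane-1-carboxylate | COC(=O)[C@@]1(C)CCC[C@](C)(CO)[C@H]1CCC(=O)OC | intermediate
6 | methyl (1S,2R,3S)-3-formyl-2-(3-methoxy-3-oxopropyl)-1,3-dimethylcyclohexane-1-carboxylate | COC(=O)[C@@]1(C)CCC[C@](C)(C=O)[C@H]1CCC(=O)OC | intermediate
7 | methyl (1S,2R,3R)-3-ethenyl-2-(3-methoxy-3-oxopropyl)-1,3-dimethylcyclohexane-1-carboxylate | COC(=O)[C@@]1(C)CCC[C@](C)(C=C)[C@H]1CCC(=O)OC | intermediate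
8 | methyl (1S,2R,3R)-3-ethenyl-1,3-dimethyl-2-(3-oxopropyl)cyclohexane-1-carboxylate (not isolated) | COC(=O)[C@@]1(C)CCC[C@](C)(C=C)[C@H]1CCC=O | intermediate
9 | methyl (1S,2R,3R)-2-(but-3-yn-1-yl)-3-ethenyl-1,3-dimethylcyclohexane-1-carboxylate (ring-A 1,7-enyne; methyl 12,13,14,15,16-pentanor-8,9-secolabd-9(11)-en-8(17)-yn-19-oate) | COC(=O)[C@@]1(C)CCC[C@](C)(C=C)[C@H]1CCC#C | intermediate
10 | bis(pinacolato)diboron | CC1(C)OB(OC1(C)C)B1OC(C)(C)C(C)(C)O1 | starting material
11 | methyl 11-(4,4,5,5-tetramethyl-1,3,2-dioxaborolan-2-yl)-12,13,14,15,16-pentanorlabd-8(17)-en-19-oate (5α-H, 9α-H, 10β-CH3) | C=C1CC[C@@H]2[C@](C)(CCC[C@]2(C)C(=O)OC)[C@H]1CB1OC(C)(C)C(C)(C)O1 | intermediate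
12 | lithium (chloromethyl)boronate complex of 11 (not isolated) | C=C1CC[C@@H]2[C@](C)(CCC[C@]2(C)C(=O)OC)[C@H]1C[B-]1(CCl)OC(C)(C)C(C)(C)O1.[Li+] | intermediate
13 | methyl 12-(4,4,5,5-tetramethyl-1,3,2-dioxaborolan-2-yl)-13,14,15,16-tetranorlabd-8(17)-en-19-oate | C=C1CC[C@@H]2[C@](C)(CCC[C@]2(C)C(=O)OC)[C@H]1CCB1OC(C)(C)C(C)(C)O1 | intermediate
14 | but-2-yn-1-ol | CC#CCO | starting material
15 | sodium cyclic alkenylalanate (aluminium on C3 and on oxygen of the butenol, two 2-methoxyethoxy ligands; not isolated) | [Na+].CC1=CCO[Al-]1(OCCOC)OCCOC | intermediate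
16 | (Z)-3-iodobut-2-en-1-ol | C/C(I)=C/CO | intermediate
17 | (Z)-tert-butyl[(3-iodobut-2-en-1-yl)oxy]dimethylsilane | C/C(I)=C/CO[Si](C)(C)C(C)(C)C | intermediate
18 | (E)-[4-(tert-butyldimethylsilyloxy)but-2-en-2-yl]lithium (lithium cis to CH2O; not isolated) | C/C([Li])=C/CO[Si](C)(C)C(C)(C)C | intermediate
19 | lithium alkenyl(alkyl)boronate complex from 13 and 18 (not isolated) | C=C1CC[C@@H]2[C@](C)(CCC[C@]2(C)C(=O)OC)[C@H]1CC[B-]1(/C(C)=C\CO[Si](C)(C)C(C)(C)C)OC(C)(C)C(C)(C)O1.[Li+] | intermediate
20 | β-iodoboronate after 1,2-migration (boron and C12 on C13, iodine on C14; two anti-adduct diastereomers, C13 and C14 left undefined; not isolated) | C=C1CC[C@@H]2[C@](C)(CCC[C@]2(C)C(=O)OC)[C@H]1CCC(C)(B1OC(C)(C)C(C)(C)O1)C(I)CO[Si](C)(C)C(C)(C)C | intermediate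
21 | methyl 15-(tert-butyldimethylsilyloxy)labda-8(17),13E-dien-19-oate | C=C1CC[C@@H]2[C@](C)(CCC[C@]2(C)C(=O)OC)[C@H]1CC/C(C)=C/CO[Si](C)(C)C(C)(C)C | intermediate
22 | methyl 15-hydroxylabda-8(17),13E-dien-19-oate | C=C1CC[C@@H]2[C@](C)(CCC[C@]2(C)C(=O)OC)[C@H]1CC/C(C)=C/CO | intermediate
23 | palmitoyl chloride | CCCCCCCCCCCCCCCC(=O)Cl | starting material
24 | methyl 15-(hexadecanoyloxy)labda-8(17),13E-dien-19-oate (CNP0157008.1) | C=C1CC[C@@H]2[C@](C)(CCC[C@]2(C)C(=O)OC)[C@H]1CC/C(C)=C/COC(=O)CCCCCCCCCCCCCCC | target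

Total step count: 14. Longest linear sequence: 12 steps (steps 1–9 and 12–14, from 1 to 24).

Steps most likely to fail

1. Step 8. The palladium hydride may add with palladium on C17, the alkyne or the alkenylpalladium may be borylated before ring closure, β-hydride elimination may outrun boron capture, or facial selectivity at C9 may be poor. The fallback sets out from 9 and returns at 11, closing ring B stoichiometrically. C-Silylation of 9 (LiN(i-Pr)2, TMSCl, THF, −78 °C) would give methyl (1S,2R,3R)-3-ethenyl-1,3-dimethyl-2-[4-(trimethylsilyl)but-3-yn-1-yl]cyclohexane-1-carboxylate F1. Zirconocene-mediated enyne bicyclisation (Cp2ZrCl2, n-BuLi, THF, −78 → 25 °C) would form the same C8–C9 bond in the zirconacyclopentene F2. Iodinolysis of its alkyl–zirconium bond (I2, 1 equiv) followed by protonolysis of the alkenyl–zirconium bond (HCl) would give methyl 11-iodo-17-(trimethylsilyl)-12,13,14,15,16-pentanorlabd-8(17)E-en-19-oate F3. Protodesilylation (CF3CO2H, CH2Cl2) would give methyl 11-iodo-12,13,14,15,16-pentanorlabd-8(17)-en-19-oate F4. Copper-catalysed borylation of the primary iodide (CuI, PPh3, LiOMe, B2pin2, DMF) would then give 11.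

2. Step 2. Oxidation at the benzylic C7 may compete with ring cleavage, or the arene may be degraded incompletely. The fallback sets out from 1 and returns at 3, cleaving the free phenol with ozone. Selective esterification of the acid (MeI, KHCO3, DMF) would give methyl 12-hydroxypodocarpa-8,11,13-trien-19-oate F5. Exhaustive ozonolysis (O3, MeOH/CH2Cl2, −78 °C) with oxidative work-up (H2O2, HCO2H) would give diacid 3.

3. Step 12. The boronate complex may form incompletely, the alkenyllithium may attack elsewhere, or the elimination may lose stereospecificity and erode the 13E geometry. The fallback sets out from 13 and returns at 21, making the C12–C13 bond by cross-coupling with retention.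
   - Oxidation of 13 (NaBO3·4H2O, THF/H2O) would give methyl 12-hydroxy-13,14,15,16-tetranorlabd-8(17)-en-19-oate F6.
   - Iodination (I2, PPh3, imidazole) would give methyl 12-iodo-13,14,15,16-tetranorlabd-8(17)-en-19-oate F7.
   - Separately, silylation of 14 (TBSCl, imidazole) would give tert-butyl(but-2-yn-1-yloxy)dimethylsilane F8, and syn-hydrozirconation–iodination (Cp2Zr(H)Cl; then I2) would give (E)-tert-butyl[(3-iodobut-2-en-1-yl)oxy]dimethylsilane F9.
   - Iodine–lithium exchange on F7 (t-BuLi, −78 °C) and transmetallation (ZnCl2) would give the alkylzinc chloride F10.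
   - Negishi coupling of F10 with F9 (Pd(PPh3)4, THF) would give 21.

Further compounds

F1 | step 8 | methyl (1S,2R,3R)-3-ethenyl-1,3-dimethyl-2-[4-(trimethylsilyl)but-3-yn-1-yl]cyclohexane-1-carboxylate | COC(=O)[C@@]1(C)CCC[C@](C)(C=C)[C@H]1CCC#C[Si](C)(C)C
F2 | step 8 | zirconacyclopentene (Cp2Zr bridging C17 and C11, ring B closed; cyclopentadienyl ligands drawn σ-bonded) | C[Si](C)(C)C1=C2CC[C@@H]3[C@](C)(CCC[C@]3(C)C(=O)OC)[C@H]2C[Zr]1(C1C=CC=C1)C1C=CC=C1
F3 | step 8 | methyl 11-iodo-17-(trimethylsilyl)-12,13,14,15,16-pentanorlabd-8(17)E-en-19-oate | C[Si](C)(C)/C=C1\CC[C@@H]2[C@](C)(CCC[C@]2(C)C(=O)OC)[C@H]1CI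
F4 | step 8 | methyl 11-iodo-12,13,14,15,16-pentanorlabd-8(17)-en-19-oate | C=C1CC[C@@H]2[C@](C)(CCC[C@]2(C)C(=O)OC)[C@H]1CI
F5 | step 2 | methyl 12-hydroxypodocarpa-8,11,13-trien-19-oate | COC(=O)[C@@]1(C)CCC[C@](C)(c2cc(O)ccc23)[C@H]1CC3
F6 | step 12 | methyl 12-hydroxy-13,14,15,16-tetranorlabd-8(17)-en-19-oate | C=C1CC[C@@H]2[C@](C)(CCC[C@]2(C)C(=O)OC)[C@H]1CCO
F7 | step 12 | methyl 12-iodo-13,14,15,16-tetranorlabd-8(17)-en-19-oate | C=C1CC[C@@H]2[C@](C)(CCC[C@]2(C)C(=O)OC)[C@H]1CCI
F8 | step 12 | tert-butyl(but-2-yn-1-yloxy)dimethylsilane | CC#CCO[Si](C)(C)C(C)(C)C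
F9 | step 12 | (E)-tert-butyl[(3-iodobut-2-en-1-yl)oxy]dimethylsilane | C/C(I)=C\CO[Si](C)(C)C(C)(C)C
F10 | step 12 | alkylzinc chloride derived from F7 (zinc on C12) | C=C1CC[C@@H]2[C@](C)(CCC[C@]2(C)C(=O)OC)[C@H]1CC[Zn]Cl
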